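## Structural features

The target is a 2,3-trans flavanonol of (2R,3R) configuration. It is a chroman-4-one in which ring A (5,7-dihydroxy, prenyl at C6) is fused through C4a and C8a to the pyranone ring C. Ring C carries a hydroxyl at C3 and, at C2, ring B (2',4'-dihydroxy, geranyl at C3').

The two stereocentres C2 and C3 are neighbours in ring C, with aryl and hydroxyl trans. C2 is benzylic, bonded to O1 and beta to the C4 ketone; C3 is an alpha-ketol carbon.

The fragile elements are these. Three trisubstituted olefins sit in chains that each lie between two phenols, so acid closes chromans and electrophilic oxidants epoxidise. The beta-aryloxy ketone opens under base by beta-elimination of the ring A phenoxide, which erases C2. The ortho/para-hydroxylated ring B eases heterolysis of C2–O1. The polyphenol as a whole is prone to air oxidation.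

The real difficulty is threefold. O1 must end up para to the prenyl group (6-prenyl, not 8-prenyl), which means telling apart the three oxygens of a phloroglucinol. C2 must be set in absolute terms without a basic step that opens ring C. The C3 hydroxyl and five free phenols must be produced without touching the olefins.

The key step uses the fact that C2 is a CH bonded to O1 and to ring B. In the aryl benzyl ether made from the ring A oxygen O1 and a ring B benzyl alcohol, the two hydrogens on this carbon are enantiotopic and activated by O1 and by the electron-rich ring B. They sit at the end of the six-atom chain C3–C4–C4a–C8a–O1–C2 when C3 is a carbene carbon on the ring A acyl group.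

The diazoketone and flavanone on either side of the key step are consistent with the target. C2 keeps its spatial arrangement throughout; its descriptor changes from S to R on hydroxylation only because C3 then outranks ring B.

## Logic of the disconnections

25 ⇒ 24. The two O–Si bonds at O5 and O7 are cut last. Buffered fluoride is the mildest way to a molecule in which every phenol and both terpenoid chains are exposed, and until then the ring A oxygens stay inert to base, carbene and oxidant. The skeleton is not simplified, but the end of the route is made safe. The forward step must stay near neutral, because free phenoxides of 25 open ring C.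

24 ⇒ 22 (through 23). The two O–CH2 acetal bonds on ring B are cut. Acetals are kept on ring B because they steer the metalations that build it. They are removed while the ring A prenyl group is still flanked by silyl ethers. The forward step must work without protic acid and must allow the liberated formaldehyde to be washed out before ring A is unmasked.

22 ⇒ 20 (through 21). The C3–O bond is cut. One stereocentre disappears and C3 becomes a CH2 group that a carbene can deliver. The hydroxyl returns anti to the C2 aryl group under substrate control. The forward step needs an oxygen donor that ignores three trisubstituted olefins, and an enolate that does not expel O1.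

20 ⇒ 19. The C2–C3 bond is cut. Ring C opens and the last stereocentre vanishes: 19 is achiral and its O1–CH2 hydrogens are enantiotopic. This is the only cut that turns C2 into a prochiral CH2 held six atoms from a reactive C3. The forward step must pick one hydrogen by catalyst control and must prefer C–H insertion to attack on the ether oxygens. For that reason O5 and O7 carry triisopropylsilyl groups. A group with C–H alpha to oxygen at O5 would offer a second 1,6 C–H bond. A smaller silyl group would shield O5 less and would migrate more easily to the enolate oxygens of 17 and 21.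

19 ⇒ 16 (through 17 and 18). The C3=N bond is cut. The diazo group comes from the methyl ketone by activation as a trifluoroacetyl derivative. This avoids diazomethane and a hindered aroyl chloride. The forward step needs clean kinetic enolisation of a ketone flanked by two ortho oxygens.

16 ⇒ 15 + 8. The O1–CH2 bond is cut. This splits the molecule into a ring A half and a ring B half of similar size. The forward step needs 15 to have exactly one free phenol, the one para to the prenyl group, and needs the silyl ethers already in place. Exchanging acetals for silyl ethers on ring A after the coupling would require telling ring A acetals from ring B acetals, so it is avoided.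

15 ⇒ 12 ⇒ 10 + 11 ⇒ 9 (through 13 and 14). The C6–CH2 bond of the prenyl group is transposed to an O–CH2 bond, which is then cut together with two O–Si bonds. A Claisen/Cope sequence from the ether oxygen places the chain para to that oxygen, which is exactly the O1/C6 relation. No isomers need separating and no selective protection among three hydroxyls is needed. The silylation of 9 stops at two groups because the third hydroxyl is chelated. The forward steps need silyl ethers that survive about 200 °C and a Cope terminus that accepts the chain between two bulky groups.

8 ⇒ 7 ⇒ 5 ⇒ 2 + 3 ⇒ 1 (through 6 and 4). The cuts are a C–H bond (reduction level), the C1'–CHO bond, the C3'–CH2 bond of the geranyl chain and the two O–CH2 acetal bonds. Two successive ortho-metalations fix the 1,2,3,4 pattern of ring B with no isomers, the first between both acetals and the second next to one. The second metalation must be faster than removal of a benzylic allylic hydrogen of the chain.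

## Other disconnections considered

Alternative 1: The cut is the C4a–C5 bond, so ring A is made last. Forward, the dihydropyranone A2 already holds ring C with both stereocentres and carries at C8a a CH2–CO–CH(prenyl)–CO2Me chain. Base would make C4a acylate on the ester carbon, and the triketone would enolise to the phloroglucinol ring of A1. In its favour, the position of the prenyl group is written into the chain, since its carbon lies between the carbonyls that become C5 and C7. No Claisen rearrangement and no discrimination between phloroglucinol oxygens is needed. On ring A regiochemistry this plan is better than the chosen one, and it is equal or better in needing no protecting groups on ring A. Against it, A2 has its C3 hydrogen alpha and its C2–O1 bond beta to the C4 ketone, so base may epimerise C3 or open ring C. The most acidic hydrogen is the methine between the two chain carbonyls; removing it makes the ester a poor electrophile, so a polyanion would be needed. O-acylation to a pyranone competes with C-acylation. A2 must be built with two stereocentres by separate asymmetric chemistry. A1 still carries three acetals whose removal needs acid with the ring A phenols already free beside the prenyl group, which is worse than the chosen end. Mechanistically the chosen insertion has one decision (which hydrogen), while this closure has several competing enolates. In step count the alternative should be longer, because chain extension and both stereocentres come before its key step.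

Alternative 2: The cut is the C3–C4 bond. Forward, A4 is a ring A aroylsilane whose O1 carries the CH(ring B)–CHO unit. A chiral lithium phosphite would add to the acylsilane, and a 1,2 silyl shift from carbon to oxygen would give an acyl anion equivalent at C4. This adds to the aldehyde carbon C3; silyl transfer to the new alkoxide and loss of phosphite would give A3. The alpha-aryloxy aldehyde centre racemises by enolisation, so one enantiomer could be drawn off. In its favour, ring closure, both stereocentres and the C3 oxygen would arrive together with no oxidant. That is better than the chosen plan, which needs a separate hydroxylation beside three olefins. It also avoids a diazo compound, a safety point on which it is better. Against it, the catalyst would have to choose between exchanging enantiomers of A4 and fix the C2/C3 relation at once, intramolecularly and with an enolisable aldehyde. The secure ground of the silyl benzoin reaction is intermolecular, with non-enolisable aryl aldehydes. The aroylsilane is flanked by two ortho oxygens and is hindered, and A4 is prone to self-condensation. The differentiation of ring A oxygens is the same problem as in the chosen plan (equal). A3 with four acetals again ends in an acidic deprotection (worse). In step count the two plans are about level: the alternative saves the hydroxylation but spends steps on the acylsilane and the aldehyde.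

Alternative 3: Two bonds are cut, O1–C8a and C4–C4a. Forward, fluoride (CsF) would convert the silyl triflate A6 into the aryne A8. The benzylic alkoxide of the anti hydroxy ester A7 would add to the aryne carbon remote from the neighbouring acetal oxygen (future C8a). The aryl anion left at C4a would acylate on the ester and close ring C to A5. In its favour, this is the most convergent plan: two bonds and a ring in one step, against one bond in the chosen key step. Both stereocentres come ready-made in A7, for instance from an auxiliary-controlled anti glycolate aldol with 7. There is no diazo compound and no oxidation at C3. On convergence and on the reliability of the stereochemical source it is better than the chosen plan, and its longest linear sequence would probably be equal or shorter. Against it, the aryl anion must acylate faster than it is protonated by the hydroxyl of a second molecule of A7. The alkoxide of A7 can fragment by retro-aldol under the basic fluoride conditions, which would scramble both centres. C3 can epimerise. Arynes undergo ene reactions with trisubstituted olefins bearing allylic hydrogens, and three such olefins are present. A6 is a pentasubstituted benzene that needs a regiocontrolled ortho-silylation. A5 with five acetals ends in a global acidic deprotection of the fully unmasked prenylated polyphenol, which is worse than the buffered fluoride end of the chosen plan. Mechanistically the alternative strings three events with a leak at each; the chosen plan has one event with one main competitor.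

Key step: step 10

Assumption: one enantiomer of Rh2(PTTL)4 is taken to deliver (2S)-20; the sense of induction on this substrate is not known in advance, and that enantiomer is chosen by trial.

## Route

Step 1
Reactants: 1 resorcinol
Product: 2 1,3-bis(methoxymethoxy)benzene
Conditions: MOMCl (2.5 equiv), i-Pr2NEt (3 equiv), CH2Cl2, 0 °C → rt
Reagents that add atoms: chloromethyl methyl ether (MOMCl), COCCl
Why: Williamson-type O-alkylation of both phenols by the reactive alpha-chloro ether; the acetals direct the two ortho-lithiations that follow, and on ring B no O–CH2–O group can reach the later carbene.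

Step 2
Reactants: 2 1,3-bis(methoxymethoxy)benzene; 3 geranyl bromide
Product: 5 geranyl arene (2-[(2E)-3,7-dimethylocta-2,6-dienyl]-1,3-bis(methoxymethoxy)benzene), via aryllithium 4 (not isolated)
Conditions: n-BuLi (1.1 equiv), THF, 0 °C → rt; then CuI (10 mol %), 3, −78 °C → rt
Reagents that add atoms: none
Why: Directed ortho-metalation removes the hydrogen flanked by both acetal oxygens to give 4; copper-catalysed SN2 substitution at the primary carbon of 3 keeps the E olefin and avoids allylic transposition.

Step 3
Reactants: 5 geranyl arene
Product: 7 ring B aldehyde (3-[(2E)-3,7-dimethylocta-2,6-dienyl]-2,4-bis(methoxymethoxy)benzaldehyde), via aryllithium 6 (not isolated)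
Conditions: n-BuLi (1.2 equiv), TMEDA, THF, 0 °C; then DMF, 0 °C → rt; then H2O
Reagents that add atoms: N,N-dimethylformamide (DMF), CN(C)C=O
Why: Second directed ortho-metalation next to one acetal oxygen (the two free ortho sites are equivalent), then formylation of 6 with DMF; coordination of the TMEDA-activated base to the acetal should make ring lithiation faster than removal of a benzylic allylic hydrogen of the chain.

Step 4
Reactants: 7 ring B aldehyde
Product: 8 ring B benzyl alcohol ([3-[(2E)-3,7-dimethylocta-2,6-dienyl]-2,4-bis(methoxymethoxy)phenyl]methanol)
Conditions: NaBH4, MeOH, 0 °C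
Reagents that add atoms: none
Why: Borohydride reduction of the aldehyde; olefins and acetals are inert.

Step 5
Reactants: 9 2',4',6'-trihydroxyacetophenone
Product: 10 bis-silyl ether (1-[2-hydroxy-4,6-bis(triisopropylsilyloxy)phenyl]ethanone)
Conditions: TIPSCl (2.2 equiv), imidazole, DMF, 0 °C → rt
Reagents that add atoms: chlorotriisopropylsilane (TIPSCl), CC(C)[Si](Cl)(C(C)C)C(C)C
Why: Silylation of the para hydroxyl and of one of the two equivalent ortho hydroxyls; the last hydroxyl stays free because it is hydrogen-bonded to the carbonyl. Triisopropylsilyl has no C–H alpha to oxygen, shields the oxygen from the later carbene and resists oxygen-to-oxygen migration to the enolates of steps 9 and 11.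

Step 6
Reactants: 10 bis-silyl ether; 11 prenol (3-methylbut-2-en-1-ol)
Product: 12 prenyl ether (1-[2-(3-methylbut-2-enyloxy)-4,6-bis(triisopropylsilyloxy)phenyl]ethanone)
Conditions: PPh3, DIAD, THF, 0 °C → rt
Reagents that add atoms: none
Why: Mitsunobu etherification of the chelated phenol with a primary allylic alcohol; the neutral conditions spare the aryl silyl ethers, and substitution at the primary carbon gives the unrearranged prenyl ether.

Step 7
Reactants: 12 prenyl ether
Product: 15 ring A phenol (1-[6-hydroxy-3-(3-methylbut-2-enyl)-2,4-bis(triisopropylsilyloxy)phenyl]ethanone), via ortho dienone 13 (not isolated), via para dienone 14 (not isolated)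
Conditions: PhNEt2, 200 °C, argon
Reagents that add atoms: none
Why: Aromatic Claisen rearrangement followed by a Cope shift (para-Claisen): the first [3,3] shift to the only free ortho carbon gives 13, a second [3,3] shift carries the chain to the para carbon as a normal prenyl group (14), and enolisation gives 15. The chain arrives para to the liberated hydroxyl and between the two silyloxy groups, which is the O1/C6 relation of the target; the reaction type is known for 2-prenyloxy-4,6-dialkoxyacetophenones.

Step 8
Reactants: 15 ring A phenol; 8 ring B benzyl alcohol
Product: 16 benzyl ether ketone (1-[6-{[3-[(2E)-3,7-dimethylocta-2,6-dienyl]-2,4-bis(methoxymethoxy)phenyl]methoxy}-3-(3-methylbut-2-enyl)-2,4-bis(triisopropylsilyloxy)phenyl]ethanone)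
Conditions: PPh3, DIAD, THF, 0 °C → rt
Reagents that add atoms: none
Why: Mitsunobu etherification: the only free phenol of 15 displaces the activated primary benzylic hydroxyl of 8. No base is present, so silyl ethers, acetals and olefins survive, and the electron-rich benzyl group never has to be handled as a halide.

Step 9
Reactants: 16 benzyl ether ketone
Product: 19 diazoketone (2-diazo-1-[6-{[3-[(2E)-3,7-dimethylocta-2,6-dienyl]-2,4-bis(methoxymethoxy)phenyl]methoxy}-3-(3-methylbut-2-enyl)-2,4-bis(triisopropylsilyloxy)phenyl]ethanone), via lithium enolate 17 (not isolated), via trifluoroacetyl ketone 18 (not isolated)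
Conditions: LiN(SiMe3)2 (1.1 equiv), THF, −78 °C; CF3CO2CH2CF3 (1.2 equiv), −78 °C; AcOH, extractive work-up; crude 18, p-ABSA (1.5 equiv), Et3N (1.5 equiv), H2O (1 equiv), MeCN, rt
Reagents that add atoms: 4-acetamidobenzenesulfonyl azide (p-ABSA), CC(=O)Nc1ccc(cc1)S(=O)(=O)N=[N+]=[N-]
Why: Detrifluoroacetylative diazo transfer: the kinetic enolate 17 is C-acylated to 18, whose activated methylene accepts the diazo group from the sulfonyl azide while the trifluoroacetyl group leaves on the sulfonamide. This avoids diazomethane and an acid chloride of the hindered ring A.

Step 10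
Reactants: 19 diazoketone
Product: 20 flavanone ((2S)-2-[3-[(2E)-3,7-dimethylocta-2,6-dienyl]-2,4-bis(methoxymethoxy)phenyl]-6-(3-methylbut-2-enyl)-5,7-bis(triisopropylsilyloxy)chroman-4-one)
Conditions: Rh2(PTTL)4 (2 mol %) of the enantiomeric series that gives (2S)-20, CH2Cl2, −20 → 0 °C, 19 added slowly
Reagents that add atoms: none
Why: Rh2(PTTL)4, a divalent rhodium tetracarboxylate, takes up the diazo carbon of 19 at an axial site and loses N2 to give an electrophilic rhodium-bound carbene at C3, a transient catalytic species. This carbene inserts into one of the two enantiotopic hydrogens of the O1–CH2 group in a single three-centre step with hydride-transfer character, the positive charge building at C2 being stabilised by O1 and by the 2,4-dioxygenated ring B; C2–C3 forms and the catalyst is released. The closest known reaction type is the enantioselective intramolecular C–H insertion of ortho-alkoxyaryl diazoketones to chroman-4-ones under chiral dirhodium carboxylates. Ring C closes by a 1,6 insertion through a chair-like six-membered transition state made of C3, C4, C4a, C8a, O1 and C2 with ring B equatorial; a five-membered alternative does not exist because the fifth atom of the chain is O1. C2 is the only new stereocentre and is controlled by the catalyst: the chiral pocket of the four N-phthaloyl-tert-leucinate ligands decides which benzylic hydrogen is reached, and C3 remains a CH2 group. The step needs insertion to be faster than ylide formation at O1 or O5, cyclopropanation and carbene dimerisation. The substrate secures this with a doubly activated, hydridic C–H bond, a weakly basic O1 (an aryl ether oxygen conjugated with the acylated ring A), a bulky silyl group that shields O5 and has no C–H alpha to oxygen, and olefins that cannot reach the carbene without strain; slow addition keeps 19 dilute.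

Step 11
Reactants: 20 flavanone
Product: 22 protected flavanonol ((2R,3R)-2-[3-[(2E)-3,7-dimethylocta-2,6-dienyl]-2,4-bis(methoxymethoxy)phenyl]-3-hydroxy-6-(3-methylbut-2-enyl)-5,7-bis(triisopropylsilyloxy)chroman-4-one), via sodium enolate 21 (not isolated)
Conditions: NaN(SiMe3)2 (1.3 equiv), THF, −78 °C; 2-(phenylsulfonyl)-3-phenyloxaziridine (1.5 equiv), −78 °C; AcOH quench at −78 °C
Reagents that add atoms: 2-(phenylsulfonyl)-3-phenyloxaziridine (Davis oxaziridine), O=S(=O)(c1ccccc1)N1OC1c1ccccc1
Why: Davis oxidation of the kinetic enolate 21: the N-sulfonyloxaziridine transfers oxygen to C3 from the face anti to the C2 aryl group, which should give the 2,3-trans (3R) alcohol, and it does not epoxidise isolated trisubstituted olefins at −78 °C. Low temperature and a cold acidic quench should keep 21 from expelling the ring A phenoxide, so C2 is preserved.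

Step 12
Reactants: 22 protected flavanonol
Product: 24 ring B diol ((2R,3R)-2-[3-[(2E)-3,7-dimethylocta-2,6-dienyl]-2,4-dihydroxyphenyl]-3-hydroxy-6-(3-methylbut-2-enyl)-5,7-bis(triisopropylsilyloxy)chroman-4-one), via tris(trimethylsilyl) ether 23 (not isolated)
Conditions: TMSOTf (6 equiv), 2,2'-bipyridyl (9 equiv), MeCN, 0 °C → rt; then H2O, rt
Reagents that add atoms: none
Why: Silyl triflate/bipyridyl cleavage of aromatic methoxymethyl ethers: each aryl acetal becomes the aryl trimethylsilyl ether with transfer of the methoxymethyl group to a pyridine nitrogen (the C3 hydroxyl is silylated in passing, giving 23), and water then hydrolyses the three trimethylsilyl ethers. No protic acid is present, so the geranyl chain should not cyclise onto the new phenols, and ring A is still silylated while formaldehyde is released and washed out.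

Step 13
Reactants: 24 ring B diol
Product: 25 target ((2R,3R)-2-[3-[(2E)-3,7-dimethylocta-2,6-dienyl]-2,4-dihydroxyphenyl]-3,5,7-trihydroxy-6-(3-methylbut-2-enyl)chroman-4-one)
Conditions: Bu4NF (2.5 equiv), AcOH (2.5 equiv), THF, 0 °C
Reagents that add atoms: none
Why: Fluoride cleavage of the two aryl silyl ethers; acetic acid buffers the phenoxides, which guards against ring-opening epimerisation at C2 and against oxidation of the polyphenol.

## Compound list

1 | resorcinol | Oc1cccc(O)c1 | starting material
2 | 1,3-bis(methoxymethoxy)benzene | COCOc1cccc(OCOC)c1 | intermediate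
3 | geranyl bromide, (2E)-1-bromo-3,7-dimethylocta-2,6-diene | CC(C)=CCC/C(C)=C/CBr | starting material
4 | [2,6-bis(methoxymethoxy)phenyl]lithium (formed in the flask) | [Li]c1c(OCOC)cccc1OCOC | intermediate
5 | 2-[(2E)-3,7-dimethylocta-2,6-dienyl]-1,3-bis(methoxymethoxy)benzene | CC(C)=CCC/C(C)=C/Cc1c(OCOC)cccc1OCOC | intermediate
6 | [3-[(2E)-3,7-dimethylocta-2,6-dienyl]-2,4-bis(methoxymethoxy)phenyl]lithium (formed in the flask) | CC(C)=CCC/C(C)=C/Cc1c(OCOC)ccc([Li])c1OCOC | intermediate
7 | 3-[(2E)-3,7-dimethylocta-2,6-dienyl]-2,4-bis(methoxymethoxy)benzaldehyde | CC(C)=CCC/C(C)=C/Cc1c(OCOC)ccc(C=O)c1OCOC | intermediate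
8 | [3-[(2E)-3,7-dimethylocta-2,6-dienyl]-2,4-bis(methoxymethoxy)phenyl]methanol | CC(C)=CCC/C(C)=C/Cc1c(OCOC)ccc(CO)c1OCOC | intermediate
9 | 2',4',6'-trihydroxyacetophenone | CC(=O)c1c(O)cc(O)cc1O | starting material
10 | 1-[2-hydroxy-4,6-bis(triisopropylsilyloxy)phenyl]ethanone | CC(=O)c1c(O)cc(O[Si](C(C)C)(C(C)C)C(C)C)cc1O[Si](C(C)C)(C(C)C)C(C)C | intermediate
11 | prenol, 3-methylbut-2-en-1-ol | CC(C)=CCO | starting material
12 | 1-[2-(3-methylbut-2-enyloxy)-4,6-bis(triisopropylsilyloxy)phenyl]ethanone | CC(=O)c1c(OCC=C(C)C)cc(O[Si](C(C)C)(C(C)C)C(C)C)cc1O[Si](C(C)C)(C(C)C)C(C)C | intermediate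
13 | ortho dienone, 2-acetyl-6-(2-methylbut-3-en-2-yl)-3,5-bis(triisopropylsilyloxy)cyclohexa-2,4-dien-1-one (racemic, formed in the flask) | CC(=O)C1=C(O[Si](C(C)C)(C(C)C)C(C)C)C=C(O[Si](C(C)C)(C(C)C)C(C)C)C(C(C)(C)C=C)C1=O | intermediate
14 | para dienone, 2-acetyl-4-(3-methylbut-2-enyl)-3,5-bis(triisopropylsilyloxy)cyclohexa-2,5-dien-1-one (racemic, formed in the flask) | CC(=O)C1=C(O[Si](C(C)C)(C(C)C)C(C)C)C(CC=C(C)C)C(O[Si](C(C)C)(C(C)C)C(C)C)=CC1=O | intermediate
15 | 1-[6-hydroxy-3-(3-methylbut-2-enyl)-2,4-bis(triisopropylsilyloxy)phenyl]ethanone | CC(=O)c1c(O)cc(O[Si](C(C)C)(C(C)C)C(C)C)c(CC=C(C)C)c1O[Si](C(C)C)(C(C)C)C(C)C | intermediate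
16 | ring A methyl ketone with the ring B benzyl ether at O1 and silyl ethers at O5 and O7 | CC(C)=CCC/C(C)=C/Cc1c(OCOC)ccc(COc2cc(O[Si](C(C)C)(C(C)C)C(C)C)c(CC=C(C)C)c(O[Si](C(C)C)(C(C)C)C(C)C)c2C(C)=O)c1OCOC | intermediate
17 | lithium enolate of 16 (formed in the flask) | CC(C)=CCC/C(C)=C/Cc1c(OCOC)ccc(COc2cc(O[Si](C(C)C)(C(C)C)C(C)C)c(CC=C(C)C)c(O[Si](C(C)C)(C(C)C)C(C)C)c2C(=C)O[Li])c1OCOC | intermediate
18 | trifluoroacetyl ketone, the 4,4,4-trifluoro-1,3-dione derived from 16 (crude, not purified) | CC(C)=CCC/C(C)=C/Cc1c(OCOC)ccc(COc2cc(O[Si](C(C)C)(C(C)C)C(C)C)c(CC=C(C)C)c(O[Si](C(C)C)(C(C)C)C(C)C)c2C(=O)CC(=O)C(F)(F)F)c1OCOC | intermediate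
19 | ring A diazomethyl ketone with the ring B benzyl ether at O1 | CC(C)=CCC/C(C)=C/Cc1c(OCOC)ccc(COc2cc(O[Si](C(C)C)(C(C)C)C(C)C)c(CC=C(C)C)c(O[Si](C(C)C)(C(C)C)C(C)C)c2C(=O)C=[N+]=[N-])c1OCOC | intermediate
20 | (2S)-flavanone with ring A triisopropylsilyl ethers and ring B methoxymethyl ethers | CC(C)=CCC/C(C)=C/Cc1c(OCOC)ccc([C@H]2Oc3cc(O[Si](C(C)C)(C(C)C)C(C)C)c(CC=C(C)C)c(O[Si](C(C)C)(C(C)C)C(C)C)c3C(=O)C2)c1OCOC | intermediate
21 | sodium enolate of 20, (2S) (formed in the flask) | CC(C)=CCC/C(C)=C/Cc1c(OCOC)ccc([C@H]2Oc3cc(O[Si](C(C)C)(C(C)C)C(C)C)c(CC=C(C)C)c(O[Si](C(C)C)(C(C)C)C(C)C)c3C([O-])=C2)c1OCOC.[Na+] | intermediate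
22 | (2R,3R)-3-hydroxyflavanone with ring A triisopropylsilyl ethers and ring B methoxymethyl ethers | CC(C)=CCC/C(C)=C/Cc1c(OCOC)ccc([C@H]2Oc3cc(O[Si](C(C)C)(C(C)C)C(C)C)c(CC=C(C)C)c(O[Si](C(C)C)(C(C)C)C(C)C)c3C(=O)[C@@H]2O)c1OCOC | intermediate
23 | (2R,3R)-3,2',4'-tris(trimethylsilyl) ether with ring A triisopropylsilyl ethers (formed in the flask) | CC(C)=CCC/C(C)=C/Cc1c(O[Si](C)(C)C)ccc([C@H]2Oc3cc(O[Si](C(C)C)(C(C)C)C(C)C)c(CC=C(C)C)c(O[Si](C(C)C)(C(C)C)C(C)C)c3C(=O)[C@@H]2O[Si](C)(C)C)c1O[Si](C)(C)C | intermediate
24 | (2R,3R)-flavanonol with free ring B phenols and ring A triisopropylsilyl ethers | CC(C)=CCC/C(C)=C/Cc1c(O)ccc([C@H]2Oc3cc(O[Si](C(C)C)(C(C)C)C(C)C)c(CC=C(C)C)c(O[Si](C(C)C)(C(C)C)C(C)C)c3C(=O)[C@@H]2O)c1O | intermediate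
25 | CNP0166115.1, (2R,3R)-2-[3-[(2E)-3,7-dimethylocta-2,6-dienyl]-2,4-dihydroxyphenyl]-3,5,7-trihydroxy-6-(3-methylbut-2-enyl)chroman-4-one | CC(C)=CCC/C(C)=C/Cc1c(O)ccc([C@H]2Oc3cc(O)c(CC=C(C)C)c(O)c3C(=O)[C@@H]2O)c1O | target

## Step count and least certain steps

Total step count: 13. Longest linear sequence: 10 steps (steps 1, 2, 3, 4, 8, 9, 10, 11, 12, 13 from 1). The ring A branch (steps 5, 6, 7) joins at step 8.

Step 10 (key step). The most likely failure is attack of the carbene on the lone pair of O1, forming a five-membered oxonium ylide that rearranges by 1,2-shift of the electron-rich benzyl group, so the ring contracts instead of inserting. The second risk is weak discrimination of the two enantiotopic hydrogens, since the induction of this catalyst on this substrate is assumed. The fallback uses a different bond construction and sets out from 15 and 7. Aldol addition of the dilithio derivative of 15 to 7 (LiN(SiMe3)2, THF, −78 °C) gives the racemic aldol adduct F1. F1 loses water on warming to give the (E)-2'-hydroxychalcone F2. Enantioselective 6-endo oxa-Michael closure of F2 under a cinchona-derived bifunctional thiourea base (whichever pseudoenantiomer gives the 2S flavanone) returns to the route at 20, with preparative chiral chromatography if the enrichment is insufficient.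

Step 11. The most likely failure is beta-elimination of the ring A phenoxide from 21, which opens ring C and, on reclosure, erodes the configuration at C2. Capture of 21 by the sulfonimine formed from the oxidant is a second risk. The fallback sets out from 20 and avoids a free enolate. Soft enolisation (TMSOTf, Et3N, CH2Cl2, −20 °C) gives the trimethylsilyl enol ether F3. Rubottom oxidation with dimethyldioxirane (1.0 equiv, acetone/CH2Cl2, −78 °C) relies on the far higher nucleophilicity of the silyl enol ether compared with the chain olefins; a citric acid/MeOH work-up returns to the route at 22.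

Step 7. The most likely failure is enolisation of 13 before the second shift, which would leave the chain at the ortho carbon as a 1,1-dimethylallyl group; the para carbon lies between two bulky silyloxy groups, which slows the Cope shift. Thermal loss or migration of a silyl group is a second risk. The fallback sets out from 9. C-prenylation with prenyl bromide and DBU in THF gives the C-prenyl triol F4, a single isomer by symmetry. Silylation of the para hydroxyl (TIPSCl, 1 equiv, imidazole) gives the mono-silyl ether F5. Mitsunobu coupling with 8 at the less hindered of the two ortho hydroxyls gives the hydroxy benzyl ether F6. Silylation of the remaining chelated hydroxyl (TIPSOTf, 2,6-lutidine) returns to the route at 16.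

Step 12. The most likely failure is incomplete exchange at the hindered 2'-acetal, or capture of the released formaldehyde by the electron-rich ring B before work-up. The fallback sets out from 22, reverses the order of the deprotections and changes the mechanism. Bu4NF/AcOH (THF, 0 °C) gives the 5,7-diol F7 with the ring B acetals intact. Methanolysis with HCl in MeOH at rt, where formaldehyde is trapped as its dimethyl acetal, returns to the route at 25.

## Further compounds

F1 | step 10 | racemic aldol adduct of 15 and 7 | CC(C)=CCC/C(C)=C/Cc1c(OCOC)ccc(C(O)CC(=O)c2c(O)cc(O[Si](C(C)C)(C(C)C)C(C)C)c(CC=C(C)C)c2O[Si](C(C)C)(C(C)C)C(C)C)c1OCOC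
F2 | step 10 | (E)-2'-hydroxychalcone from F1 | CC(C)=CCC/C(C)=C/Cc1c(OCOC)ccc(/C=C/C(=O)c2c(O)cc(O[Si](C(C)C)(C(C)C)C(C)C)c(CC=C(C)C)c2O[Si](C(C)C)(C(C)C)C(C)C)c1OCOC
F3 | step 11 | trimethylsilyl enol ether of 20, (2S) | CC(C)=CCC/C(C)=C/Cc1c(OCOC)ccc([C@H]2Oc3cc(O[Si](C(C)C)(C(C)C)C(C)C)c(CC=C(C)C)c(O[Si](C(C)C)(C(C)C)C(C)C)c3C(O[Si](C)(C)C)=C2)c1OCOC
F4 | step 7 | 1-[2,4,6-trihydroxy-3-(3-methylbut-2-enyl)phenyl]ethanone | CC(=O)c1c(O)cc(O)c(CC=C(C)C)c1O
F5 | step 7 | 1-[2,6-dihydroxy-3-(3-methylbut-2-enyl)-4-(triisopropylsilyloxy)phenyl]ethanone | CC(=O)c1c(O)cc(O[Si](C(C)C)(C(C)C)C(C)C)c(CC=C(C)C)c1O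
F6 | step 7 | analogue of 16 with a free hydroxyl in place of the silyl ether next to the acetyl group | CC(C)=CCC/C(C)=C/Cc1c(OCOC)ccc(COc2cc(O[Si](C(C)C)(C(C)C)C(C)C)c(CC=C(C)C)c(O)c2C(C)=O)c1OCOC
F7 | step 12 | (2R,3R)-flavanonol with free ring A phenols and ring B methoxymethyl ethers | CC(C)=CCC/C(C)=C/Cc1c(OCOC)ccc([C@H]2Oc3cc(O)c(CC=C(C)C)c(O)c3C(=O)[C@@H]2O)c1OCOC
A1 | alternative 1 | 5,7-dihydroxy-6-prenyl flavanonol with ring B and C3 oxygens as methoxymethyl ethers | CC(C)=CCC/C(C)=C/Cc1c(OCOC)ccc([C@H]2Oc3cc(O)c(CC=C(C)C)c(O)c3C(=O)[C@@H]2OCOC)c1OCOC
A2 | alternative 1 | (2R,3R)-2-aryl-3-(methoxymethoxy)-2,3-dihydropyran-4-one with a prenylated beta-keto ester chain at C8a | CC(C)=CCC/C(C)=C/Cc1c(OCOC)ccc([C@H]2OC(CC(=O)C(CC=C(C)C)C(=O)OC)=CC(=O)[C@@H]2OCOC)c1OCOC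
A3 | alternative 2 | trans flavanonol 3-O-dimethylphenylsilyl tetra(methoxymethyl) ether | CC(C)=CCC/C(C)=C/Cc1c(OCOC)ccc([C@H]2Oc3cc(OCOC)c(CC=C(C)C)c(OCOC)c3C(=O)[C@@H]2O[Si](C)(C)c2ccccc2)c1OCOC
A4 | alternative 2 | racemic ring A aroyl(dimethylphenyl)silane with the 2-aryl-2-aryloxyacetaldehyde unit at O1 | CC(C)=CCC/C(C)=C/Cc1c(OCOC)ccc(C(C=O)Oc2cc(OCOC)c(CC=C(C)C)c(OCOC)c2C(=O)[Si](C)(C)c3ccccc3)c1OCOC
A5 | alternative 3 | trans flavanonol penta(methoxymethyl) ether | CC(C)=CCC/C(C)=C/Cc1c(OCOC)ccc([C@H]2Oc3cc(OCOC)c(CC=C(C)C)c(OCOC)c3C(=O)[C@@H]2OCOC)c1OCOC
A6 | alternative 3 | 3,5-bis(methoxymethoxy)-4-(3-methylbut-2-enyl)-2-(trimethylsilyl)phenyl trifluoromethanesulfonate | O=S(=O)(Oc1cc(OCOC)c(CC=C(C)C)c(OCOC)c1[Si](C)(C)C)C(F)(F)F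
A7 | alternative 3 | methyl (2R,3R)-3-aryl-3-hydroxy-2-(methoxymethoxy)propanoate, aryl = 3-geranyl-2,4-bis(methoxymethoxy)phenyl | CC(C)=CCC/C(C)=C/Cc1c(OCOC)ccc([C@@H](O)[C@@H](OCOC)C(=O)OC)c1OCOC
A8 | alternative 3 | 3,5-bis(methoxymethoxy)-4-(3-methylbut-2-enyl)benzyne | COCOC1=C(CC=C(C)C)C(OCOC)=CC#C1
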